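Labels: the upper chroman is benzo ring A fused to pyran ring C (O1, C2, C3, C4, C4a, C8a); ring B is the aryl group on C3; ring D is the central arene (D1 on C4, D2 OMe, D4 OH, D6 on C3'); the lower chroman is pyran ring E (O1' to C4') fused to benzo ring F.
Retrosynthesis: after the four O-benzyl groups and an alkoxy group on C2 are removed, one operation cuts C4–D1, C3–C4 and O1–C2; ring E is then cut at O1'–C2' and at C3'–C4'.
Enabling feature: C4 is the benzylic carbon of ring A ortho to O1 and carries ring D, so ring A can pass through an o-quinone methide whose methide carbon is C4, set free when a ring D aryl anion adds to an O-Boc salicylaldehyde.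
Forward order: ring E is closed first on the brominated ring D fragment (enolate benzylation, reduction, Mitsunobu); ring C is then closed in one flask by carbonyl addition, Boc transfer with elimination and [4+2] cycloaddition with the ring B enol ether; acetal reduction and hydrogenolysis finish.
Stereochemistry: C3' comes from an (R)-4-benzyloxazolidinone alkylation; C3 and C4 come from the E geometry of the enol ether, the endo mode and the (1R,2S)-2-phenylcyclohexyl group on the enol ether oxygen.

Key step: step 19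

Assumption: the (1R,2S)-auxiliary is taken to react through the s-trans enol ether with its phenyl group covering the face that would lead to the wrong enantiomeric series, so that C3 forms as R and C4 as S; the (1S,2R)-alcohol is equally available should the sense prove opposite.

Step 1
Reactants: 1 2,4-dihydroxybenzaldehyde
Product: 2 4-(benzyloxy)-2-hydroxybenzaldehyde
Conditions: BnBr (1.0 equiv), NaHCO3, MeCN, 80 °C
Reagents that add atoms: benzyl bromide BrCc1ccccc1
Why: Williamson etherification is selective for the 4-hydroxyl because the 2-hydroxyl is held in a hydrogen bond to the aldehyde and is the weaker nucleophile under a mild base.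

Step 2
Reactants: 2 4-(benzyloxy)-2-hydroxybenzaldehyde
Product: 3 4-(benzyloxy)-2-[(tert-butoxycarbonyl)oxy]benzaldehyde
Conditions: Boc2O, i-Pr2NEt, DMAP (cat.), THF, 0 °C → rt
Reagents that add atoms: di-tert-butyl dicarbonate CC(C)(C)OC(=O)OC(=O)OC(C)(C)C
Why: DMAP-catalysed acylation of the remaining phenol gives the aryl tert-butyl carbonate that later hands its Boc group to the benzylic alkoxide.

Step 3
Reactants: 2 4-(benzyloxy)-2-hydroxybenzaldehyde
Product: 4 4-(benzyloxy)-2-(methoxymethoxy)benzaldehyde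
Conditions: MOMCl, i-Pr2NEt, CH2Cl2, 0 °C → rt
Reagents that add atoms: chloromethyl methyl ether COCCl
Why: O-alkylation of the phenol with MOMCl under amine base installs a group that is later removed with acid without touching benzyl ethers.

Step 4
Reactants: 4 4-(benzyloxy)-2-(methoxymethoxy)benzaldehyde
Product: 5 [4-(benzyloxy)-2-(methoxymethoxy)phenyl]methanol
Conditions: NaBH4, MeOH, 0 °C
Reagents that add atoms: none
Why: Borohydride reduction of the aryl aldehyde to the benzylic alcohol leaves the acetal and the benzyl ether untouched.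

Step 5
Reactants: 5 [4-(benzyloxy)-2-(methoxymethoxy)phenyl]methanol
Product: 6 4-(benzyloxy)-1-(bromomethyl)-2-(methoxymethoxy)benzene
Conditions: CBr4, PPh3, CH2Cl2, 0 °C; used at once
Reagents that add atoms: carbon tetrabromide BrC(Br)(Br)Br
Why: Appel bromination converts the benzylic alcohol into the bromide under neutral conditions that spare the MOM ether, and the labile electron-rich bromide is carried into step 11 without storage.

Step 6
Reactants: 7 methyl 2-(3,5-dihydroxyphenyl)acetate
Product: 8 methyl 2-[3-(benzyloxy)-5-hydroxyphenyl]acetate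
Conditions: BnBr (1.0 equiv), K2CO3, acetone, reflux; diol recovered and recycled
Reagents that add atoms: benzyl bromide BrCc1ccccc1
Why: Williamson monoetherification of a symmetric resorcinol can give only one monoether, which is separable from the diether and from unreacted diol.

Step 7
Reactants: 8 methyl 2-[3-(benzyloxy)-5-hydroxyphenyl]acetate
Product: 9 methyl 2-[3-acetoxy-5-(benzyloxy)phenyl]acetate
Conditions: Ac2O, pyridine, DMAP (cat.), CH2Cl2, rt
Reagents that add atoms: acetic anhydride CC(=O)OC(C)=O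
Why: Acetylation turns the free phenol into a weakly donating acetoxy group, so that the benzyloxy group alone directs the bromination that follows.

Step 8
Reactants: 9 methyl 2-[3-acetoxy-5-(benzyloxy)phenyl]acetate
Product: 10 methyl 2-[3-acetoxy-5-(benzyloxy)-2-bromophenyl]acetate
Conditions: NBS, MeCN, 0 °C → rt, dark
Reagents that add atoms: N-bromosuccinimide O=C1CCC(=O)N1Br
Why: Electrophilic aromatic bromination with NBS in MeCN goes para to the benzyloxy group, the only strong donor, which is the carbon between the acetoxy group and the side chain and becomes D1.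

Step 9
Reactants: 10 methyl 2-[3-acetoxy-5-(benzyloxy)-2-bromophenyl]acetate
Product: 12 2-[5-(benzyloxy)-2-bromo-3-methoxyphenyl]acetic acid, via disodium phenoxide carboxylate 11 (not isolated)
Conditions: NaOH, H2O–MeOH, rt; Me2SO4, 40 °C; NaOH, reflux; then HCl
Reagents that add atoms: dimethyl sulfate COS(=O)(=O)OC; sodium hydroxide [Na+].[OH-]
Why: Hydroxide cleaves the aryl acetate and the methyl ester, dimethyl sulfate methylates the phenoxide in aqueous alkali (classical phenol O-methylation), and the final alkaline reflux saponifies any methyl ester formed at the carboxylate.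

Step 10
Reactants: 12 2-[5-(benzyloxy)-2-bromo-3-methoxyphenyl]acetic acid; 13 (R)-4-benzyl-1,3-oxazolidin-2-one
Product: 15 (R)-4-benzyl-3-{2-[5-(benzyloxy)-2-bromo-3-methoxyphenyl]acetyl}-1,3-oxazolidin-2-one, via mixed pivalic anhydride 14 (not isolated)
Conditions: PivCl, Et3N, THF, −20 °C; then 13, LiCl, → rt
Reagents that add atoms: none
Why: Mixed-anhydride N-acylation of the oxazolidinone under LiCl/Et3N activation attaches the Evans auxiliary without handling an enolisable arylacetyl chloride.

Step 11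
Reactants: 15 (R)-4-benzyl-3-{2-[5-(benzyloxy)-2-bromo-3-methoxyphenyl]acetyl}-1,3-oxazolidin-2-one; 6 4-(benzyloxy)-1-(bromomethyl)-2-(methoxymethoxy)benzene
Product: 17 (R)-4-benzyl-3-{(2R)-2-[5-(benzyloxy)-2-bromo-3-methoxyphenyl]-3-[4-(benzyloxy)-2-(methoxymethoxy)phenyl]propanoyl}-1,3-oxazolidin-2-one, via sodium enolate 16 (not isolated)
Conditions: NaN(SiMe3)2, THF, −78 °C; then 6, −78 → −40 °C; AcOH quench
Reagents that add atoms: none
Why: Evans alkylation, in which the chelated Z sodium enolate is benzylated on the face opposite the 4-benzyl group of the (R)-auxiliary, sets the future C3' as R (C3'–C4' bond).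

Step 12
Reactants: 17 (R)-4-benzyl-3-{(2R)-2-[5-(benzyloxy)-2-bromo-3-methoxyphenyl]-3-[4-(benzyloxy)-2-(methoxymethoxy)phenyl]propanoyl}-1,3-oxazolidin-2-one
Product: 18 (2R)-2-[5-(benzyloxy)-2-bromo-3-methoxyphenyl]-3-[4-(benzyloxy)-2-(methoxymethoxy)phenyl]propan-1-ol
Conditions: LiBH4, H2O (1 equiv), Et2O, 0 °C
Reagents that add atoms: none
Why: LiBH4 reduces the imide carbonyl to the primary alcohol and releases the auxiliary, without epimerising the α-aryl centre or touching the aryl bromide.

Step 13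
Reactants: 18 (2R)-2-[5-(benzyloxy)-2-bromo-3-methoxyphenyl]-3-[4-(benzyloxy)-2-(methoxymethoxy)phenyl]propan-1-ol
Product: 19 5-(benzyloxy)-2-{(2R)-2-[5-(benzyloxy)-2-bromo-3-methoxyphenyl]-3-hydroxypropyl}phenol
Conditions: HCl (cat.), MeOH, 40 °C
Reagents that add atoms: none
Why: Acid-catalysed acetal exchange with methanol removes the phenolic MOM group while the benzyl ethers, the aryl bromide and the stereocentre are inert.

Step 14
Reactants: 19 5-(benzyloxy)-2-{(2R)-2-[5-(benzyloxy)-2-bromo-3-methoxyphenyl]-3-hydroxypropyl}phenol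
Product: 20 (3R)-7-(benzyloxy)-3-[5-(benzyloxy)-2-bromo-3-methoxyphenyl]chroman
Conditions: PPh3, DIAD, THF, 0 °C → rt
Reagents that add atoms: none
Why: Intramolecular Mitsunobu etherification (6-exo-tet attack of the phenol on the activated primary alcohol) closes pyran ring E without involving the stereocentre.

Step 15
Reactants: 21 2,6-dimethoxyphenol
Product: 22 2-(benzyloxy)-1,3-dimethoxybenzene
Conditions: BnBr, K2CO3, DMF, 60 °C
Reagents that add atoms: benzyl bromide BrCc1ccccc1
Why: Williamson benzylation protects the phenol and leaves the two flanking methoxy groups as the directing groups for formylation.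

Step 16
Reactants: 22 2-(benzyloxy)-1,3-dimethoxybenzene
Product: 24 3-(benzyloxy)-2,4-dimethoxybenzaldehyde, via aryl iminium salt 23 (not isolated)
Conditions: POCl3, DMF, 80 °C; then aq. NaOAc
Reagents that add atoms: N,N-dimethylformamide CN(C)C=O; water O
Why: Vilsmeier–Haack formylation of a 1,2,3-trialkoxybenzene occurs at C4, para to one terminal methoxy group and ortho to the other, because the central alkoxy group is twisted out of conjugation.

Step 17
Reactants: 24 3-(benzyloxy)-2,4-dimethoxybenzaldehyde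
Product: 25 2-(benzyloxy)-4-[(E)-2-iodoethenyl]-1,3-dimethoxybenzene
Conditions: CrCl2, CHI3, THF, 0 °C → rt
Reagents that add atoms: iodoform IC(I)I
Why: Takai olefination of the aryl aldehyde with the geminal dichromium reagent from CHI3 and CrCl2 gives the (E)-vinyl iodide through the favoured anti elimination.

Step 18
Reactants: 25 2-(benzyloxy)-4-[(E)-2-iodoethenyl]-1,3-dimethoxybenzene; 26 (1R,2S)-2-phenylcyclohexan-1-ol
Product: 27 2-(benzyloxy)-1,3-dimethoxy-4-[(E)-2-{[(1R,2S)-2-phenylcyclohexyl]oxy}ethenyl]benzene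
Conditions: CuI (10 mol %), 3,4,7,8-tetramethyl-1,10-phenanthroline (20 mol %), Cs2CO3, toluene, 80 °C
Reagents that add atoms: none
Why: Ullmann-type CuI/phenanthroline C–O coupling of a vinyl iodide with an aliphatic alcohol proceeds with retention of alkene geometry and does not touch the carbinol stereocentres.

Step 19
Reactants: 20 (3R)-7-(benzyloxy)-3-[5-(benzyloxy)-2-bromo-3-methoxyphenyl]chroman; 3 4-(benzyloxy)-2-[(tert-butoxycarbonyl)oxy]benzaldehyde; 27 2-(benzyloxy)-1,3-dimethoxy-4-[(E)-2-{[(1R,2S)-2-phenylcyclohexyl]oxy}ethenyl]benzene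
Product: 31 (2S,3R,4S)-7-(benzyloxy)-3-[3-(benzyloxy)-2,4-dimethoxyphenyl]-4-{4-(benzyloxy)-2-[(3R)-7-(benzyloxy)chroman-3-yl]-6-methoxyphenyl}-2-{[(1R,2S)-2-phenylcyclohexyl]oxy}chroman, via aryllithium 28 (not isolated), via arylmagnesium bromide 29 (not isolated), via o-quinone methide 30 (not isolated)
Conditions: n-BuLi, THF, −78 °C; MgBr2·OEt2, → 0 °C; then 3 and 27 (excess), toluene, −78 °C → rt
Reagents that add atoms: none
Why: Bromine–lithium exchange and transmetalation give arylmagnesium bromide 29, which adds to the aldehyde of 3 (C4–D1 bond); the magnesium alkoxide takes over the Boc group from the neighbouring phenol oxygen and the freed phenoxide expels tert-butyl carbonate to give the (E)-o-quinone methide 30 with ring D on the methide carbon. The closest known reaction type is the organomagnesium-triggered release of o-quinone methides from O-Boc salicylaldehydes with in situ capture by chiral enol ethers in an inverse-electron-demand hetero-Diels–Alder reaction. Ring C closes by this intermolecular [4+2] cycloaddition, the nucleophilic β-carbon of 27 bonding to C4 and the quinone methide oxygen to C2. C2 and C3 are trans because the E geometry of the enol ether is carried over suprafacially, C4 is cis to the C2 alkoxy group because that group sits endo under the heterodiene while ring D sits outside on the E methide, and the absolute sense (2S,3R,4S) follows from the phenyl group of the auxiliary covering one face of the s-trans enol ether. The step needs chemoselective attack on the aldehyde in preference to the carbonate (secured by the higher electrophilicity of the aldehyde at −78 °C), regioselectivity (secured by the polarity match of the enol ether β-carbon with the methide carbon) and facial selectivity (secured by the auxiliary, with the enol ether in excess so that it outruns self-condensation of 30). The resident C3' centre beside the methide carbon may reinforce or oppose the auxiliary, which is why a dominant auxiliary available in both enantiomeric forms is used.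

Step 20
Reactants: 31 (2S,3R,4S)-7-(benzyloxy)-3-[3-(benzyloxy)-2,4-dimethoxyphenyl]-4-{4-(benzyloxy)-2-[(3R)-7-(benzyloxy)chroman-3-yl]-6-methoxyphenyl}-2-{[(1R,2S)-2-phenylcyclohexyl]oxy}chroman
Product: 32 (3R,4S)-7-(benzyloxy)-3-[3-(benzyloxy)-2,4-dimethoxyphenyl]-4-{4-(benzyloxy)-2-[(3R)-7-(benzyloxy)chroman-3-yl]-6-methoxyphenyl}chroman
Conditions: Et3SiH, BF3·OEt2, CH2Cl2, −78 → −20 °C
Reagents that add atoms: none
Why: Ionic hydrogenation, in which BF3·OEt2 ionises the exocyclic C2–O bond to the ring oxocarbenium ion and Et3SiH reduces it to the C2 methylene, releases the auxiliary alcohol and leaves C3 and C4 untouched.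

Step 21
Reactants: 32 (3R,4S)-7-(benzyloxy)-3-[3-(benzyloxy)-2,4-dimethoxyphenyl]-4-{4-(benzyloxy)-2-[(3R)-7-(benzyloxy)chroman-3-yl]-6-methoxyphenyl}chroman
Product: 33 (3R,4S)-3-(3-hydroxy-2,4-dimethoxyphenyl)-4-{4-hydroxy-2-[(3R)-7-hydroxychroman-3-yl]-6-methoxyphenyl}chroman-7-ol (CNP0305801.1)
Conditions: H2 (1 atm), Pd/C, EtOAc–MeOH, rt
Reagents that add atoms: none
Why: Hydrogenolysis over Pd/C cleaves the four aryl benzyl ethers, while the chroman C–O bonds are not benzylic and the diarylmethine C–H is inert.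

Compound list
1 | 2,4-dihydroxybenzaldehyde | O=Cc1ccc(O)cc1O | starting material
2 | 4-(benzyloxy)-2-hydroxybenzaldehyde | O=Cc1ccc(OCc2ccccc2)cc1O | intermediate
3 | 4-(benzyloxy)-2-[(tert-butoxycarbonyl)oxy]benzaldehyde (ring A aldehyde) | CC(C)(C)OC(=O)Oc1cc(OCc2ccccc2)ccc1C=O | intermediate
4 | 4-(benzyloxy)-2-(methoxymethoxy)benzaldehyde | COCOc1cc(OCc2ccccc2)ccc1C=O | intermediate
5 | [4-(benzyloxy)-2-(methoxymethoxy)phenyl]methanol | COCOc1cc(OCc2ccccc2)ccc1CO | intermediate
6 | 4-(benzyloxy)-1-(bromomethyl)-2-(methoxymethoxy)benzene | COCOc1cc(OCc2ccccc2)ccc1CBr | intermediate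
7 | methyl 2-(3,5-dihydroxyphenyl)acetate | COC(=O)Cc1cc(O)cc(O)c1 | starting material
8 | methyl 2-[3-(benzyloxy)-5-hydroxyphenyl]acetate | COC(=O)Cc1cc(O)cc(OCc2ccccc2)c1 | intermediate
9 | methyl 2-[3-acetoxy-5-(benzyloxy)phenyl]acetate | COC(=O)Cc1cc(OC(C)=O)cc(OCc2ccccc2)c1 | intermediate
10 | methyl 2-[3-acetoxy-5-(benzyloxy)-2-bromophenyl]acetate | COC(=O)Cc1cc(OCc2ccccc2)cc(OC(C)=O)c1Br | intermediate
11 | disodium 2-[5-(benzyloxy)-2-bromo-3-oxidophenyl]acetate (not isolated) | [Na+].[Na+].[O-]C(=O)Cc1cc(OCc2ccccc2)cc([O-])c1Br | intermediate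
12 | 2-[5-(benzyloxy)-2-bromo-3-methoxyphenyl]acetic acid | OC(=O)Cc1cc(OCc2ccccc2)cc(OC)c1Br | intermediate
13 | (R)-4-benzyl-1,3-oxazolidin-2-one | O=C1N[C@H](Cc2ccccc2)CO1 | starting material
14 | 2-[5-(benzyloxy)-2-bromo-3-methoxyphenyl]acetic pivalic anhydride (not isolated) | CC(C)(C)C(=O)OC(=O)Cc1cc(OCc2ccccc2)cc(OC)c1Br | intermediate
15 | (R)-4-benzyl-3-{2-[5-(benzyloxy)-2-bromo-3-methoxyphenyl]acetyl}-1,3-oxazolidin-2-one | O=C1OC[C@@H](Cc2ccccc2)N1C(=O)Cc1cc(OCc2ccccc2)cc(OC)c1Br | intermediate
16 | sodium (1Z)-1-[(4R)-4-benzyl-2-oxo-1,3-oxazolidin-3-yl]-2-[5-(benzyloxy)-2-bromo-3-methoxyphenyl]ethen-1-olate (not isolated) | [Na+].[O-]/C(=C\c1cc(OCc2ccccc2)cc(OC)c1Br)N1[C@H](Cc2ccccc2)COC1=O | intermediate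
17 | (R)-4-benzyl-3-{(2R)-2-[5-(benzyloxy)-2-bromo-3-methoxyphenyl]-3-[4-(benzyloxy)-2-(methoxymethoxy)phenyl]propanoyl}-1,3-oxazolidin-2-one | O=C1OC[C@@H](Cc2ccccc2)N1C(=O)[C@H](Cc1ccc(OCc2ccccc2)cc1OCOC)c1cc(OCc2ccccc2)cc(OC)c1Br | intermediate
18 | (2R)-2-[5-(benzyloxy)-2-bromo-3-methoxyphenyl]-3-[4-(benzyloxy)-2-(methoxymethoxy)phenyl]propan-1-ol | OC[C@H](Cc1ccc(OCc2ccccc2)cc1OCOC)c1cc(OCc2ccccc2)cc(OC)c1Br | intermediate
19 | 5-(benzyloxy)-2-{(2R)-2-[5-(benzyloxy)-2-bromo-3-methoxyphenyl]-3-hydroxypropyl}phenol | OC[C@H](Cc1ccc(OCc2ccccc2)cc1O)c1cc(OCc2ccccc2)cc(OC)c1Br | intermediate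
20 | (3R)-7-(benzyloxy)-3-[5-(benzyloxy)-2-bromo-3-methoxyphenyl]chroman (lower bromide) | COc1cc(OCc2ccccc2)cc([C@@H]2COc3cc(OCc4ccccc4)ccc3C2)c1Br | intermediate
21 | 2,6-dimethoxyphenol | COc1cccc(OC)c1O | starting material
22 | 2-(benzyloxy)-1,3-dimethoxybenzene | COc1cccc(OC)c1OCc1ccccc1 | intermediate
23 | {[3-(benzyloxy)-2,4-dimethoxyphenyl]methylidene}dimethylammonium dichlorophosphate (not isolated) | COc1ccc(C=[N+](C)C)c(OC)c1OCc1ccccc1.[O-]P(=O)(Cl)Cl | intermediate
24 | 3-(benzyloxy)-2,4-dimethoxybenzaldehyde | COc1ccc(C=O)c(OC)c1OCc1ccccc1 | intermediate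
25 | 2-(benzyloxy)-4-[(E)-2-iodoethenyl]-1,3-dimethoxybenzene | COc1ccc(/C=C/I)c(OC)c1OCc1ccccc1 | intermediate
26 | (1R,2S)-2-phenylcyclohexan-1-ol | O[C@@H]1CCCC[C@H]1c1ccccc1 | starting material
27 | 2-(benzyloxy)-1,3-dimethoxy-4-[(E)-2-{[(1R,2S)-2-phenylcyclohexyl]oxy}ethenyl]benzene (ring B enol ether) | COc1ccc(/C=C/O[C@@H]2CCCC[C@H]2c2ccccc2)c(OC)c1OCc1ccccc1 | intermediate
28 | {4-(benzyloxy)-2-[(3R)-7-(benzyloxy)chroman-3-yl]-6-methoxyphenyl}lithium (not isolated) | COc1cc(OCc2ccccc2)cc([C@@H]2COc3cc(OCc4ccccc4)ccc3C2)c1[Li] | intermediate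
29 | {4-(benzyloxy)-2-[(3R)-7-(benzyloxy)chroman-3-yl]-6-methoxyphenyl}magnesium bromide (not isolated) | COc1cc(OCc2ccccc2)cc([C@@H]2COc3cc(OCc4ccccc4)ccc3C2)c1[Mg]Br | intermediate
30 | (6E)-3-(benzyloxy)-6-({4-(benzyloxy)-2-[(3R)-7-(benzyloxy)chroman-3-yl]-6-methoxyphenyl}methylidene)cyclohexa-2,4-dien-1-one (o-quinone methide, not isolated) | O=C1C=C(OCc2ccccc2)C=C/C1=C\c1c(OC)cc(OCc2ccccc2)cc1[C@@H]1COc2cc(OCc3ccccc3)ccc2C1 | intermediate
31 | (2S,3R,4S)-7-(benzyloxy)-3-[3-(benzyloxy)-2,4-dimethoxyphenyl]-4-{4-(benzyloxy)-2-[(3R)-7-(benzyloxy)chroman-3-yl]-6-methoxyphenyl}-2-{[(1R,2S)-2-phenylcyclohexyl]oxy}chroman | COc1ccc([C@@H]2[C@@H](O[C@@H]3CCCC[C@H]3c3ccccc3)Oc3cc(OCc4ccccc4)ccc3[C@H]2c2c(OC)cc(OCc3ccccc3)cc2[C@@H]2COc3cc(OCc4ccccc4)ccc3C2)c(OC)c1OCc1ccccc1 | intermediate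
32 | (3R,4S)-7-(benzyloxy)-3-[3-(benzyloxy)-2,4-dimethoxyphenyl]-4-{4-(benzyloxy)-2-[(3R)-7-(benzyloxy)chroman-3-yl]-6-methoxyphenyl}chroman | COc1ccc([C@@H]2COc3cc(OCc4ccccc4)ccc3[C@H]2c2c(OC)cc(OCc3ccccc3)cc2[C@@H]2COc3cc(OCc4ccccc4)ccc3C2)c(OC)c1OCc1ccccc1 | intermediate
33 | (3R,4S)-3-(3-hydroxy-2,4-dimethoxyphenyl)-4-{4-hydroxy-2-[(3R)-7-hydroxychroman-3-yl]-6-methoxyphenyl}chroman-7-ol (CNP0305801.1) | COc1ccc([C@@H]2COc3cc(O)ccc3[C@H]2c2c(OC)cc(O)cc2[C@@H]2COc3cc(O)ccc3C2)c(OC)c1O | target

Total step count: 21.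
Longest linear sequence: 12 steps (from 7 through steps 6 to 14, then steps 19 to 21).

Steps most likely to fail

Step 19. The doubly ortho-substituted arylmagnesium may add to the aldehyde too slowly or attack the carbonate instead, the quinone methide may be lost to self-condensation before the β-aryl enol ether engages, or facial control may erode if the C3' centre opposes the auxiliary. The fallback separates the carbonyl addition from the cycloaddition; it sets out from 20, 2 and 27 and comes back at 31. Aryllithium 28, made from 20 as before, would be added at −78 °C to the sodium phenoxide of aldehyde 2 (NaH, THF), where no carbonate competes, to give after work-up [4-(benzyloxy)-2-hydroxyphenyl]{4-(benzyloxy)-2-[(3R)-7-(benzyloxy)chroman-3-yl]-6-methoxyphenyl}methanol F1 as a mixture of carbinol epimers. F1 and enol ether 27 would then be stirred in toluene over 4 Å molecular sieves with a catalytic phosphoric acid diester (diphenyl phosphate, or an enantiopure BINOL-derived phosphoric acid as a second control element). Dehydration of o-hydroxybenzyl alcohols in this way is a known route to o-quinone methides for [4+2] reactions with electron-rich alkenes, and slow release of the quinone methide in the presence of the trap should give 31.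

Step 18. The copper-catalysed C–O coupling may stall on the hindered secondary alcohol, and the styryl iodide may be lost by dehydrohalogenation or isomerise under the basic conditions. The fallback builds the enol ether from the alcohol side; it sets out from 26 and 22 and comes back at 27. Alcohol 26 would be treated with KH and trichloroethylene to give (1R,2S)-2-phenylcyclohexyl (E)-1,2-dichloroethenyl ether F2, and this with n-BuLi (THF, −78 °C, then MeOH) to give (1R,2S)-2-phenylcyclohexyl ethynyl ether F3. Hydroboration of F3 with pinacolborane under Cp2Zr(H)Cl catalysis would give 4,4,5,5-tetramethyl-2-[(E)-2-{[(1R,2S)-2-phenylcyclohexyl]oxy}ethenyl]-1,3,2-dioxaborolane F4. Benzyl ether 22 would be brominated with NBS in MeCN, para to a methoxy group, to give 2-(benzyloxy)-4-bromo-1,3-dimethoxybenzene F5. Suzuki–Miyaura coupling of F4 with F5 (Pd(PPh3)4, a zerovalent palladium catalyst, K3PO4, dioxane–water, 80 °C) should then give 27, its E geometry fixed by the syn hydroboration.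

Step 20. After ionisation of the acetal the oxocarbenium ion may lose the C3 proton (4H-chromene formation and erosion of C3), or the endocyclic C–O bond may ionise and the ring-opened cation be reduced. The fallback takes the acetal carbon down in three known operations; it sets out from 31 and comes back at 32. Hydrolysis of 31 (aq. HCl, THF, rt) would give (3R,4S)-7-(benzyloxy)-3-[3-(benzyloxy)-2,4-dimethoxyphenyl]-4-{4-(benzyloxy)-2-[(3R)-7-(benzyloxy)chroman-3-yl]-6-methoxyphenyl}chroman-2-ol F6 as a mixture of anomers, into which either mode of C–O cleavage converges. NaBH4 in EtOH would reduce the open hydroxy-aldehyde form of F6 to (2R,3S)-3-[4-(benzyloxy)-2-hydroxyphenyl]-2-[3-(benzyloxy)-2,4-dimethoxyphenyl]-3-{4-(benzyloxy)-2-[(3R)-7-(benzyloxy)chroman-3-yl]-6-methoxyphenyl}propan-1-ol F7. Mitsunobu closure of F7 (PPh3, DIAD, THF), the same ring closure as used for ring E, should give 32.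

Further compounds
F1 | step 19 | [4-(benzyloxy)-2-hydroxyphenyl]{4-(benzyloxy)-2-[(3R)-7-(benzyloxy)chroman-3-yl]-6-methoxyphenyl}methanol (both carbinol epimers) | Oc1cc(OCc2ccccc2)ccc1C(O)c1c(OC)cc(OCc2ccccc2)cc1[C@@H]1COc2cc(OCc3ccccc3)ccc2C1
F2 | step 18 | (1R,2S)-2-phenylcyclohexyl (E)-1,2-dichloroethenyl ether | Cl/C=C(/Cl)O[C@@H]1CCCC[C@H]1c1ccccc1
F3 | step 18 | (1R,2S)-2-phenylcyclohexyl ethynyl ether | C#CO[C@@H]1CCCC[C@H]1c1ccccc1
F4 | step 18 | 4,4,5,5-tetramethyl-2-[(E)-2-{[(1R,2S)-2-phenylcyclohexyl]oxy}ethenyl]-1,3,2-dioxaborolane | CC1(C)OB(/C=C/O[C@@H]2CCCC[C@H]2c2ccccc2)OC1(C)C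
F5 | step 18 | 2-(benzyloxy)-4-bromo-1,3-dimethoxybenzene | COc1ccc(Br)c(OC)c1OCc1ccccc1
F6 | step 20 | (3R,4S)-7-(benzyloxy)-3-[3-(benzyloxy)-2,4-dimethoxyphenyl]-4-{4-(benzyloxy)-2-[(3R)-7-(benzyloxy)chroman-3-yl]-6-methoxyphenyl}chroman-2-ol (both anomers) | COc1ccc([C@@H]2C(O)Oc3cc(OCc4ccccc4)ccc3[C@H]2c2c(OC)cc(OCc3ccccc3)cc2[C@@H]2COc3cc(OCc4ccccc4)ccc3C2)c(OC)c1OCc1ccccc1
F7 | step 20 | (2R,3S)-3-[4-(benzyloxy)-2-hydroxyphenyl]-2-[3-(benzyloxy)-2,4-dimethoxyphenyl]-3-{4-(benzyloxy)-2-[(3R)-7-(benzyloxy)chroman-3-yl]-6-methoxyphenyl}propan-1-ol | COc1ccc([C@H](CO)[C@@H](c2ccc(OCc3ccccc3)cc2O)c2c(OC)cc(OCc3ccccc3)cc2[C@@H]2COc3cc(OCc4ccccc4)ccc3C2)c(OC)c1OCc1ccccc1
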